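The ring A oxirane is installed last: the target is traced to its deoxy compound, whose ring A (C1 carries the CH2 linker, C2 the isopropenyl group, C5 the methyl group) holds the only trisubstituted alkene, C5=C6. The key step exploits this C5=C6 bond, the most electron-rich of three C=C bonds: one enzymatic oxygen-atom transfer forms both C–O bonds, closes the oxirane and sets C5 and C6 on the face syn to the C1 linker. The precursor comes from (S)-carvone and an allylic iodide made from limonene-1,2-diol that already carries the ring B cis-bromohydrin, joined by enolate alkylation and finished by reductive 1,3-transposition of the enone.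

Key step: step 10

Remarks on the chemistry:
- Ring B is numbered C1' (carbinol carbon), C2' (C–Br) and C4' (carbon bonded to the central alkene carbon).
- Cyclic sulfite 2 is stereogenic at sulfur and is expected as a mixture of sulfur epimers that converge on oxidation.
- The C1 descriptor of ring A changes (R in 11 and 12, S in 15 and 16, R in 17) only through CIP priorities; the geometry, linker trans to the C2 isopropenyl group, stays the same.
- Assumption: a P450 BM3 variant with the required selectivity is obtainable by screening and directed evolution.

Step 1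
Reactants: 1 (1S,2S,4R)-limonene-1,2-diol
Product: 3 trans-fused cyclic sulfate of diol 1 (1,3,2-dioxathiolane 2,2-dioxide on C1'/C2'; carbon stereocentres unchanged), via cyclic sulfite 2 (not isolated)
Conditions: SOCl2 (1.1 equiv), Et3N, CH2Cl2, 0 °C; filter, concentrate; then RuCl3·xH2O (0.5 mol%), NaIO4 (1.1 equiv), MeCN/H2O, 0 °C, short contact time
Reagents that add atoms: thionyl chloride, O=S(Cl)Cl; sodium periodate, [Na+].[O-]I(=O)(=O)=O
Why: Cyclic sulfite formation followed by ruthenium-catalysed oxidation to the cyclic sulfate: after a chair flip that makes both C–O bonds equatorial the trans-diol closes onto sulfur, and catalytic RuO4 with limiting periodate should oxidise tetravalent sulfur to hexavalent sulfur much faster than it attacks the isolated 1,1-disubstituted alkene; no carbon stereocentre changes.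

Step 2
Reactants: 3 cyclic sulfate of diol 1
Product: 5 (1S,2R,4R)-2-bromo-1-methyl-4-(prop-1-en-2-yl)cyclohexan-1-ol (cis-bromohydrin), via lithium alkyl sulfate 4 (not isolated)
Conditions: LiBr, THF, 50 °C; then cat. H2SO4, H2O (2 equiv), THF, rt
Reagents that add atoms: lithium bromide, [Li+].[Br-]
Why: SN2 opening of a 1,2-cyclic sulfate by bromide at secondary C2' (tertiary C1' allows no backside attack, and the tied-back equatorial C–O bonds have no antiperiplanar hydrogen for E2) inverts C2' from S to R and puts bromine cis to the C1' oxygen, after which acid hydrolysis of the sulfate monoester cleaves S–O and leaves C1' untouched.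

Step 3
Reactants: 5 cis-bromohydrin
Product: 6 triethylsilyl ether of 5
Conditions: TESOTf, 2,6-lutidine, CH2Cl2, −78 to 0 °C
Reagents that add atoms: triethylsilyl trifluoromethanesulfonate, CC[Si](CC)(CC)OS(=O)(=O)C(F)(F)F
Why: Silylation of a hindered tertiary alcohol with a silyl triflate and a non-nucleophilic base removes the only acidic proton before the hypochlorite and enolate steps; no stereocentre is affected.

Step 4
Reactants: 6 triethylsilyl ether
Product: 7 allylic chloride (isopropenyl group converted to a 3-chloroprop-1-en-2-yl group)
Conditions: Ca(OCl)2, CO2 (solid), CH2Cl2/H2O, 0 °C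
Reagents that add atoms: calcium hypochlorite, [Ca+2].[O-]Cl.[O-]Cl
Why: Ene-type allylic chlorination of an isopropenyl group by HOCl made in the flask: chloronium formation at the terminal CH2 and loss of a methyl proton shift the double bond and give the 2-substituted allyl chloride, while the bromide and the silyl ether are inert and C4' is not touched.

Step 5
Reactants: 7 allylic chloride
Product: 8 allylic iodide
Conditions: NaI, acetone, rt, dark
Reagents that add atoms: sodium iodide, [Na+].[I-]
Why: Finkelstein exchange at the primary allylic chloride, driven by precipitation of NaCl, while the hindered secondary C2' bromide should not exchange at room temperature.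

Step 6
Reactants: 9 (S)-(+)-carvone; 8 allylic iodide
Product: 11 trans-alkylated enone (ring A: C6 carbonyl, C4=C5 alkene, C1 R, C2 S; ring B silyl ether attached through the 2-substituted allyl chain), via lithium dienolate 10 (not isolated)
Conditions: LiN(iPr)2 (1.05 equiv), THF, −78 °C; then 8, −78 to −30 °C
Reagents that add atoms: none
Why: Kinetic α'-deprotonation of carvone gives the cross-conjugated lithium dienolate, and its alkylation by the allylic iodide (SN2 and SN2' give the same product) takes place at C1 of ring A on the face opposite the adjacent C2 isopropenyl group, setting C1 trans to C2 by substrate control in the thermodynamically preferred diequatorial arrangement.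

Step 7
Reactants: 11 trans-alkylated enone
Product: 12 tosylhydrazone of 11 (C=N geometry not defined)
Conditions: TsNHNH2, cat. AcOH, EtOH, 50 °C
Reagents that add atoms: p-toluenesulfonyl hydrazide, Cc1ccc(cc1)S(=O)(=O)NN
Why: Acid-catalysed condensation of the ketone with tosylhydrazide gives the conjugated tosylhydrazone needed for reductive transposition; C1 stays in the more stable trans configuration and either C=N isomer is usable.

Step 8
Reactants: 12 tosylhydrazone
Product: 15 triethylsilyl ether of the deoxy compound (ring A alkene now C5=C6), via N-boryl hydrazide 13 (not isolated), via allylic diazene 14 (not isolated)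
Conditions: catecholborane, CHCl3, 0 °C; then NaOAc·3H2O, reflux
Reagents that add atoms: none
Why: Catecholborane reduction of a conjugated tosylhydrazone with alkene transposition: hydride goes to C6, acetate triggers loss of sulfinate to the allylic diazene, and its retro-ene loss of N2 passes hydrogen to C4 so that the alkene moves from C4=C5 to C5=C6, with no stereocentre left at C6 and C1 and C2 untouched.

Step 9
Reactants: 15 silyl ether of the deoxy compound
Product: 16 deoxy compound (1S,2R,4R)-2-bromo-1-methyl-4-{3-[(1S,6S)-3-methyl-6-(prop-1-en-2-yl)cyclohex-2-en-1-yl]prop-1-en-2-yl}cyclohexan-1-ol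
Conditions: HF·pyridine, pyridine, THF, 0 °C to rt
Reagents that add atoms: none
Why: Fluoride cleavage of the tertiary triethylsilyl ether under buffered, weakly acidic conditions avoids a free alkoxide next to the C2' bromide and leaves the three alkenes alone.

Step 10
Reactants: 16 deoxy compound
Product: 17 target, (1S,2R,4R)-2-bromo-1-methyl-4-{3-[(1R,2R,3S,6S)-6-methyl-3-(prop-1-en-2-yl)-7-oxabicyclo[4.1.0]heptan-2-yl]prop-1-en-2-yl}cyclohexan-1-ol
Conditions: engineered cytochrome P450 BM3 (CYP102A1) variant, NADP+ (cat.), D-glucose, glucose dehydrogenase, air (O2), potassium phosphate buffer pH 8.0, 5% DMSO, 25 °C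
Reagents that add atoms: dioxygen, O=O
Why: Proposed new method: the ferryl-oxo porphyrin radical cation of the P450 (tetravalent iron) adds its oxygen atom to C6 of the C5=C6 bond and the resulting tertiary C5 radical collapses at once onto the same iron-bound oxygen, so both C–O bonds come from one oxygen atom in an effectively concerted, suprafacial transfer. The closest known reaction type is the P450- or peroxygenase-catalysed epoxidation of the ring alkene of limonene, in which the protein and not the substrate decides the diastereomer; what is new is the demand for that control on a brominated C20 substrate with two further alkenes. The oxirane, the only ring formed, closes by this [2+1] oxygen-atom addition (3-exo closure of the C5 radical with iron as the leaving group), and its cis fusion to ring A is enforced by the six-membered ring. The two new stereocentres, C5 (S) and C6 (R), are set together by the face of delivery, which must be syn to the C1 linker and anti to the C2 isopropenyl group; since ring A has little intrinsic facial bias this is catalyst control by the binding pocket, to be found by screening a variant panel and sharpened by directed evolution. Site selectivity among the three alkenes is supported by the substrate, because C5=C6 is the only trisubstituted and therefore most electron-rich C=C bond, whereas the two 1,1-disubstituted alkenes should react more slowly with the electrophilic oxidant. The ring B bromohydrin should survive the near-neutral aqueous medium because bromine and hydroxyl are cis and cannot close a second oxirane.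

Compound list
1 | (1S,2S,4R)-limonene-1,2-diol [(1S,2S,4R)-1-methyl-4-(prop-1-en-2-yl)cyclohexane-1,2-diol] | C=C(C)[C@@H]1CC[C@](C)(O)[C@@H](O)C1 | starting material
2 | cyclic sulfite of 1 (trans-fused 1,3,2-dioxathiolane 2-oxide on C1'/C2', mixture of sulfur epimers) | C=C(C)[C@@H]1CC[C@]2(C)OS(=O)O[C@H]2C1 | intermediate (not isolated)
3 | cyclic sulfate of 1 (trans-fused 1,3,2-dioxathiolane 2,2-dioxide on C1'/C2') | C=C(C)[C@@H]1CC[C@]2(C)OS(=O)(=O)O[C@H]2C1 | intermediate
4 | lithium (1S,2R,4R)-2-bromo-1-methyl-4-(prop-1-en-2-yl)cyclohexyl sulfate | C=C(C)[C@@H]1CC[C@](C)(OS(=O)(=O)[O-])[C@H](Br)C1.[Li+] | intermediate (not isolated)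
5 | (1S,2R,4R)-2-bromo-1-methyl-4-(prop-1-en-2-yl)cyclohexan-1-ol (Br cis to OH) | C=C(C)[C@@H]1CC[C@](C)(O)[C@H](Br)C1 | intermediate
6 | {[(1S,2R,4R)-2-bromo-1-methyl-4-(prop-1-en-2-yl)cyclohexyl]oxy}triethylsilane | C=C(C)[C@@H]1CC[C@](C)(O[Si](CC)(CC)CC)[C@H](Br)C1 | intermediate
7 | {[(1S,2R,4R)-2-bromo-4-(3-chloroprop-1-en-2-yl)-1-methylcyclohexyl]oxy}triethylsilane | C=C(CCl)[C@@H]1CC[C@](C)(O[Si](CC)(CC)CC)[C@H](Br)C1 | intermediate
8 | {[(1S,2R,4R)-2-bromo-4-(3-iodoprop-1-en-2-yl)-1-methylcyclohexyl]oxy}triethylsilane | C=C(CI)[C@@H]1CC[C@](C)(O[Si](CC)(CC)CC)[C@H](Br)C1 | intermediate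
9 | (S)-(+)-carvone | C=C(C)[C@H]1CC=C(C)C(=O)C1 | starting material
10 | lithium dienolate of 9 (cross-conjugated, O–C6=C1 and C4=C5 in ring A numbering) | C=C(C)[C@H]1CC=C(C)C(O[Li])=C1 | intermediate (not isolated)
11 | (5S,6R)-2-methyl-5-(prop-1-en-2-yl)-6-{2-[(1R,3R,4S)-3-bromo-4-methyl-4-(triethylsilyloxy)cyclohexyl]prop-2-en-1-yl}cyclohex-2-en-1-one | C=C(C[C@@H]1[C@@H](C(=C)C)CC=C(C)C1=O)[C@@H]1CC[C@](C)(O[Si](CC)(CC)CC)[C@H](Br)C1 | intermediate
12 | p-toluenesulfonylhydrazone of 11 | C=C(C[C@@H]1[C@@H](C(=C)C)CC=C(C)C1=NNS(=O)(=O)c1ccc(C)cc1)[C@@H]1CC[C@](C)(O[Si](CC)(CC)CC)[C@H](Br)C1 | intermediate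
13 | N-(1,3,2-benzodioxaborol-2-yl)-N'-tosyl hydrazide formed by hydride addition to C6 of 12 (C6 configuration not defined) | C=C(C[C@@H]1[C@@H](C(=C)C)CC=C(C)C1N(B2Oc3ccccc3O2)NS(=O)(=O)c2ccc(C)cc2)[C@@H]1CC[C@](C)(O[Si](CC)(CC)CC)[C@H](Br)C1 | intermediate (not isolated)
14 | allylic diazene (ring A C6–N=NH beside the C4=C5 alkene; C6 configuration not defined) | C=C(C[C@@H]1[C@@H](C(=C)C)CC=C(C)C1N=N)[C@@H]1CC[C@](C)(O[Si](CC)(CC)CC)[C@H](Br)C1 | intermediate (not isolated)
15 | triethylsilyl ether of 16 | C=C(C[C@@H]1[C@@H](C(=C)C)CCC(C)=C1)[C@@H]1CC[C@](C)(O[Si](CC)(CC)CC)[C@H](Br)C1 | intermediate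
16 | (1S,2R,4R)-2-bromo-1-methyl-4-{3-[(1S,6S)-3-methyl-6-(prop-1-en-2-yl)cyclohex-2-en-1-yl]prop-1-en-2-yl}cyclohexan-1-ol (deoxy compound) | C=C(C[C@@H]1[C@@H](C(=C)C)CCC(C)=C1)[C@@H]1CC[C@](C)(O)[C@H](Br)C1 | intermediate
17 | (1S,2R,4R)-2-bromo-1-methyl-4-{3-[(1R,2R,3S,6S)-6-methyl-3-(prop-1-en-2-yl)-7-oxabicyclo[4.1.0]heptan-2-yl]prop-1-en-2-yl}cyclohexan-1-ol (CNP0213097.1) | C=C(C[C@@H]1[C@@H](C(=C)C)CC[C@]2(C)O[C@H]12)[C@@H]1CC[C@](C)(O)[C@H](Br)C1 | target

Total step count: 10. Longest linear sequence: 10 steps (from diol 1; carvone 9 enters at step 6).

Steps most likely to fail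

Step 10. The process at risk is the search for a variant that combines site selectivity for C5=C6 with oxygen delivery syn to the C1 linker. Allylic hydroxylation, epoxidation of a 1,1-disubstituted alkene or poor uptake of the lipophilic substrate may dominate. The fallback uses known chemistry, sets out from 16 and returns at 17. Prilezhaev epoxidation with mCPBA (NaHCO3, CH2Cl2, −20 °C) is selective for the trisubstituted alkene and should give 17 together with the ring A epoxide epimer F1 (oxirane anti to the C1 linker); the two would be separated by chromatography. If the share of 17 is poor, the chiral dioxirane of a fructose-derived ketone with Oxone (Shi epoxidation), in the ketone antipode that proves matched, would supply reagent control of the face.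

Step 2. Backside attack at C2' of the strained trans-fused sulfate may be sluggish, because the entering bromide meets the axial C4' side chain. Ionisation or elimination at tertiary C1' may compete during opening or hydrolysis. The fallback sets out from diol 1 and returns at 6, and so also removes the oxidation of step 1, where over-oxidation of the isopropenyl group is the related hazard. Selective mesylation of the secondary hydroxyl (MsCl, Et3N, CH2Cl2, −20 °C) gives the secondary mesylate F2. Silylation (TESOTf, 2,6-lutidine) gives its triethylsilyl ether F3, which removes the neighbouring hydroxyl that could close an oxirane. LiBr in DMF at 60 °C then displaces the axial mesylate by equatorial attack with inversion, in the relaxed chair with the side chain equatorial, and gives 6 directly.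

Step 8. Hydride delivery to the hindered, doubly flanked C=N may be incomplete, the diazene may decompose without clean hydrogen transfer to C4, and the condensation of step 7 may be slow. The fallback sets out from ketone 11 and returns at 15, bypassing steps 7 and 8. Conjugate reduction with LiBH(s-Bu)3 (THF, −78 °C) and trapping of the enolate with PhNTf2 gives the enol triflate F4 (C6–OTf, C5=C6). Reductive detriflation with zerovalent palladium formed from Pd(OAc)2 and PPh3 (Bu3N, HCO2H, DMF, 60 °C) replaces the triflate by hydrogen and gives 15 with the alkene already at C5=C6.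

Further compounds
F1 | step 10 | ring A epoxide epimer of 17 (oxirane anti to the C1 linker) | C=C(C[C@@H]1[C@@H](C(=C)C)CC[C@@]2(C)O[C@@H]12)[C@@H]1CC[C@](C)(O)[C@H](Br)C1
F2 | step 2 | (1S,2S,5R)-2-hydroxy-2-methyl-5-(prop-1-en-2-yl)cyclohexyl methanesulfonate (secondary mesylate of 1) | C=C(C)[C@@H]1CC[C@](C)(O)[C@@H](OS(C)(=O)=O)C1
F3 | step 2 | triethylsilyl ether of F2 | C=C(C)[C@@H]1CC[C@](C)(O[Si](CC)(CC)CC)[C@@H](OS(C)(=O)=O)C1
F4 | step 8 | enol triflate from 11 (ring A C6–OTf, C5=C6) | C=C(C[C@@H]1[C@@H](C(=C)C)CCC(C)=C1OS(=O)(=O)C(F)(F)F)[C@@H]1CC[C@](C)(O[Si](CC)(CC)CC)[C@H](Br)C1
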